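## Retrosynthetic overview

1. Kazinol D (26) comes from 8-silylchroman 24. C8–OH is unmasked from C8–Si by Tamao–Fleming oxidation, and the same fluoride frees the two ring A phenols.
2. The plan rests on the pentasubstituted ring B. Its six carbons are read as the two-carbon units C8–C8a, C4a–C5 and C6–C7, and the pyran chain O1–C2–C3–C4 already links C8a to C4a.
3. So 24 comes from ynol ether diyne 11 and terminal alkyne 22 by a rhodium [2+2+2]. The pyran closes at the metallacycle stage, ring B closes on reductive elimination, and ring A is bought.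
4. Diyne 11 comes from methyl pent-4-ynoate (C2 to C4a), prenyl bromide, trichloroethylene (C8a–C8) and BnMe2SiCl.
5. Alkyne 22 comes from 2,4-dihydroxybenzaldehyde by O-prenylation, aromatic Claisen rearrangement, Grignard addition and ionic deoxygenation.

Key step: step 12

Remark: the target has no stereocentre and no stereodefined alkene. Racemic BINAP therefore suffices, and the transient stereocentres in 15 and 20 and the alkene geometry of 8 have no consequence.

## Route

Step 1
Reactants: 1 methyl pent-4-ynoate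
Product: 3 2-methylhex-5-yn-2-ol, via hex-5-yn-2-one 2 (not isolated)
Conditions: MeMgBr (3.3 equiv), THF, 0 °C to rt; aq NH4Cl
Reagents that add atoms: methylmagnesium bromide, C[Mg]Br
Why: Double Grignard addition to the ester, passing through ketone 2, gives the tertiary carbinol whose carbon becomes C2 with its gem-dimethyl pair, while the extra equivalent merely deprotonates the alkyne C–H, which is restored on work-up.

Step 2
Reactants: 3 2-methylhex-5-yn-2-ol; 4 prenyl bromide
Product: 5 2,9-dimethyldec-8-en-5-yn-2-ol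
Conditions: CuI (20 mol %), n-Bu4NI (20 mol %), K2CO3, DMF, rt
Reagents that add atoms: none
Why: Copper-catalysed allylation of a terminal alkyne (SN2 attack of the copper acetylide on the unhindered primary carbon of the allylic bromide) should give the linear skipped enyne and does not touch the tertiary alcohol.

Step 3
Reactants: 5 2,9-dimethyldec-8-en-5-yn-2-ol; 6 trichloroethylene
Product: 8 9-{[(E)-1,2-dichloroethenyl]oxy}-2,9-dimethyldec-2-en-5-yne, via dichloroacetylene 7 (not isolated)
Conditions: KH (1.2 equiv), THF, 0 °C; then Cl2C=CHCl, −50 °C to rt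
Reagents that add atoms: none
Why: The alkoxide strips HCl from trichloroethylene and then adds anti to the dichloroacetylene so formed, the established addition route to (E)-1,2-dichlorovinyl ethers that also accepts hindered alkoxides, and the short, cold exposure to base should keep the skipped enyne from isomerising.

Step 4
Reactants: 8 9-{[(E)-1,2-dichloroethenyl]oxy}-2,9-dimethyldec-2-en-5-yne
Product: 11 benzyl({[2,9-dimethyldec-8-en-5-yn-2-yl]oxy}ethynyl)dimethylsilane, via chloroalkynyl ether 9 (not isolated), via lithium alkoxyacetylide 10 (not isolated)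
Conditions: n-BuLi (2.1 equiv), THF, −78 to −40 °C; BnMe2SiCl, −78 to 0 °C; pH 7 buffer; Et3N-deactivated silica, product stored cold
Reagents that add atoms: benzylchlorodimethylsilane, C[Si](C)(Cl)Cc1ccccc1
Why: Elimination of HCl from the dichlorovinyl ether, chlorine–lithium exchange and C-silylation is the standard way from such ethers to substituted ynol ethers, and with exactly two equivalents of base at −78 °C the acidic vinylic C–H of 8 should be removed much faster than the doubly activated CH2 of the enyne.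

Step 5
Reactants: 12 2,4-dihydroxybenzaldehyde; 4 prenyl bromide
Product: 13 2-hydroxy-4-[(3-methylbut-2-en-1-yl)oxy]benzaldehyde
Conditions: K2CO3 (1.05 equiv), acetone, reflux
Reagents that add atoms: none
Why: Williamson etherification is selective for O4 because the 2-OH is tied up in a hydrogen bond to the formyl group and is less acidic and less nucleophilic.

Step 6
Reactants: 13 2-hydroxy-4-[(3-methylbut-2-en-1-yl)oxy]benzaldehyde
Product: 14 2-[(tert-butyldimethylsilyl)oxy]-4-[(3-methylbut-2-en-1-yl)oxy]benzaldehyde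
Conditions: TBSCl, imidazole, DMF, rt
Reagents that add atoms: tert-butyldimethylsilyl chloride, CC(C)(C)[Si](C)(C)Cl
Why: Standard imidazole-promoted silylation caps the chelated phenol, which removes the hydrogen-bond bias towards C3 and puts a bulky group next to C3 before the rearrangement.

Step 7
Reactants: 14 2-[(tert-butyldimethylsilyl)oxy]-4-[(3-methylbut-2-en-1-yl)oxy]benzaldehyde
Product: 16 2-[(tert-butyldimethylsilyl)oxy]-4-hydroxy-5-(2-methylbut-3-en-2-yl)benzaldehyde, via ortho-dienone 15 (not isolated)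
Conditions: PhNEt2, 195 °C, sealed tube, Ar
Reagents that add atoms: none
Why: Aromatic Claisen rearrangement, a [3,3]-sigmatropic shift with allyl inversion, turns the O-prenyl group into the C-bound 1,1-dimethylallyl group, should choose C5 because a quaternary carbon is not accommodated at C3 between two oxygen substituents, and ends with tautomerisation of the racemic dienone 15, whose stereocentre vanishes.

Step 8
Reactants: 16 2-[(tert-butyldimethylsilyl)oxy]-4-hydroxy-5-(2-methylbut-3-en-2-yl)benzaldehyde
Product: 17 2,4-bis[(tert-butyldimethylsilyl)oxy]-5-(2-methylbut-3-en-2-yl)benzaldehyde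
Conditions: TBSCl, imidazole, DMAP (cat.), DMF, 45 °C
Reagents that add atoms: tert-butyldimethylsilyl chloride, CC(C)(C)[Si](C)(C)Cl
Why: Silylation of the acidic para-formyl phenol should proceed despite the neighbouring quaternary carbon at slightly raised temperature and gives a silyl ether that this neighbour then shields.

Step 9
Reactants: 17 2,4-bis[(tert-butyldimethylsilyl)oxy]-5-(2-methylbut-3-en-2-yl)benzaldehyde; 18 (4-bromobut-1-yn-1-yl)trimethylsilane
Product: 20 1-{2,4-bis[(tert-butyldimethylsilyl)oxy]-5-(2-methylbut-3-en-2-yl)phenyl}-5-(trimethylsilyl)pent-4-yn-1-ol (racemic), via Grignard reagent 19 (not isolated)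
Conditions: 18, Mg, THF, rt to 40 °C; then 17, −78 to −30 °C; cold aq NH4Cl
Reagents that add atoms: none
Why: Grignard addition to the aromatic aldehyde brings in the two remaining linker carbons and the masked C6–C7 alkyne, the carbinol stereocentre forms racemic and is erased in step 10, and the cold quench prevents aryl-to-alkoxide silyl migration.

Step 10
Reactants: 20 1-{2,4-bis[(tert-butyldimethylsilyl)oxy]-5-(2-methylbut-3-en-2-yl)phenyl}-5-(trimethylsilyl)pent-4-yn-1-ol
Product: 21 (5-{2,4-bis[(tert-butyldimethylsilyl)oxy]-5-(2-methylbut-3-en-2-yl)phenyl}pent-1-yn-1-yl)trimethylsilane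
Conditions: Et3SiH (3 equiv), CF3CO2H (2 equiv), CH2Cl2, −78 to −20 °C
Reagents that add atoms: none
Why: In this ionic hydrogenation the 2,4-dioxygenated benzylic alcohol ionises under mild acid at low temperature to a strongly stabilised cation that Et3SiH reduces, under conditions too mild to protonate the monosubstituted alkene or to cleave the aryl silyl ethers and the alkynylsilane, and no ionisation-prone 2,4-bis(silyloxy)benzyl halide has to be handled.

Step 11
Reactants: 21 (5-{2,4-bis[(tert-butyldimethylsilyl)oxy]-5-(2-methylbut-3-en-2-yl)phenyl}pent-1-yn-1-yl)trimethylsilane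
Product: 22 1,5-bis[(tert-butyldimethylsilyl)oxy]-2-(2-methylbut-3-en-2-yl)-4-(pent-4-yn-1-yl)benzene
Conditions: AgNO3 (10 mol %), CH2Cl2/MeOH/H2O, rt
Reagents that add atoms: none
Why: Silver-catalysed protiodesilylation of an alkynylsilane runs at neutral pH through a silver acetylide and is therefore selective for the C(sp)–Si bond over the base-labile aryl silyl ethers.

Step 12
Reactants: 11 benzyl({[2,9-dimethyldec-8-en-5-yn-2-yl]oxy}ethynyl)dimethylsilane; 22 1,5-bis[(tert-butyldimethylsilyl)oxy]-2-(2-methylbut-3-en-2-yl)-4-(pent-4-yn-1-yl)benzene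
Product: 24 benzyl{6-[3-(2,4-bis[(tert-butyldimethylsilyl)oxy]-5-(2-methylbut-3-en-2-yl)phenyl)propyl]-2,2-dimethyl-5-(3-methylbut-2-en-1-yl)chroman-8-yl}dimethylsilane, via rhodacyclopentadiene 23 (not isolated)
Conditions: [Rh(cod)2]BF4 (10 mol %), rac-BINAP (10 mol %), CH2Cl2, H2 (1 atm, 30 min), then Ar purge; 11, 4 Å MS; 22 (1.2 equiv) by syringe pump, 20 °C
Reagents that add atoms: none
Why: Proposed new method: the cationic monovalent rhodium–BINAP fragment binds both alkynes of 11 and undergoes oxidative cyclisation to the trivalent rhodacyclopentadiene 23, which forms C8a–C4a and so closes the dihydropyran as a six-membered ring along the O1–C2–C3–C4 tether, with the gem-dimethyl group at C2 favouring the folded conformer. Alkyne 22 then inserts into the less shielded Rh–C5 bond (C5–C6) and reductive elimination joins C7 to C8, so that ring B closes as the formal [2+2+2] sum of three alkynes and monovalent rhodium is released. The closest known reaction types are cationic rhodium/BINAP cyclotrimerisations of carbon- or heteroatom-tethered 1,6- and 1,7-diynes with terminal alkynes and the same catalysis applied to aryl alkynyl ethers and phenol-linked diynes, whereas a tertiary-alkyl silyl ynol ether has not been shown as the tether. No stereocentre is formed. The step needs regioselectivity (substituted alkyne carbon at C6, CH at C7), which the BnMe2Si group on C8 should secure because it is far larger than the prenyl CH2 on C5, and chemoselectivity, which rests on the weak binding of the trisubstituted prenyl alkene and the neopentyl-type vinyl group and on slow addition of 22 against its self-trimerisation. Dry, acid-free work at or below 20 °C is essential, since warming makes a tertiary alkynyl ether expel alkene in a retro-ene process and leave a ketene, and traces of acid hydrate it.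

Step 13
Reactants: 24 benzyl{6-[3-(2,4-bis[(tert-butyldimethylsilyl)oxy]-5-(2-methylbut-3-en-2-yl)phenyl)propyl]-2,2-dimethyl-5-(3-methylbut-2-en-1-yl)chroman-8-yl}dimethylsilane
Product: 26 kazinol D, via arylsilanol 25 (not isolated)
Conditions: TBAF (5 equiv), THF, 0 °C; then MeOH, KHCO3, 30 % aq H2O2, 0 °C to rt; aq Na2S2O3
Reagents that add atoms: hydrogen peroxide, OO
Why: Fluoride adds to silicon, expels the benzyl group (safety-catch activation) and also cleaves both aryl silyl ethers, after which the heteroatom-substituted arylsilane 25 undergoes Tamao–Fleming oxidation, in which hydroperoxide binds to silicon and the aryl group migrates to oxygen so that the C8–O bond forms at the ipso carbon, while buffered peroxide leaves unactivated alkenes alone.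

## Compound list

1 | methyl pent-4-ynoate | C#CCCC(=O)OC | starting material
2 | hex-5-yn-2-one | C#CCCC(C)=O | intermediate
3 | 2-methylhex-5-yn-2-ol | C#CCCC(C)(C)O | intermediate
4 | prenyl bromide (1-bromo-3-methylbut-2-ene) | CC(C)=CCBr | starting material
5 | 2,9-dimethyldec-8-en-5-yn-2-ol | CC(C)=CCC#CCCC(C)(C)O | intermediate
6 | trichloroethylene | ClC=C(Cl)Cl | starting material
7 | dichloroacetylene | ClC#CCl | intermediate
8 | 9-{[(E)-1,2-dichloroethenyl]oxy}-2,9-dimethyldec-2-en-5-yne | CC(C)=CCC#CCCC(C)(C)O/C(Cl)=C\Cl | intermediate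
9 | 9-[(chloroethynyl)oxy]-2,9-dimethyldec-2-en-5-yne | CC(C)=CCC#CCCC(C)(C)OC#CCl | intermediate
10 | lithium {[2,9-dimethyldec-8-en-5-yn-2-yl]oxy}acetylide | CC(C)=CCC#CCCC(C)(C)OC#C[Li] | intermediate
11 | benzyl({[2,9-dimethyldec-8-en-5-yn-2-yl]oxy}ethynyl)dimethylsilane (silyl ynol ether 1,7-diyne) | CC(C)=CCC#CCCC(C)(C)OC#C[Si](C)(C)Cc1ccccc1 | intermediate
12 | 2,4-dihydroxybenzaldehyde | O=Cc1ccc(O)cc1O | starting material
13 | 2-hydroxy-4-[(3-methylbut-2-en-1-yl)oxy]benzaldehyde | O=Cc1ccc(OCC=C(C)C)cc1O | intermediate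
14 | 2-[(tert-butyldimethylsilyl)oxy]-4-[(3-methylbut-2-en-1-yl)oxy]benzaldehyde | O=Cc1ccc(OCC=C(C)C)cc1O[Si](C)(C)C(C)(C)C | intermediate
15 | 6-[(tert-butyldimethylsilyl)oxy]-3-(2-methylbut-3-en-2-yl)-4-oxocyclohexa-1,5-diene-1-carbaldehyde (racemic) | O=CC1=CC(C(C)(C)C=C)C(=O)C=C1O[Si](C)(C)C(C)(C)C | intermediate
16 | 2-[(tert-butyldimethylsilyl)oxy]-4-hydroxy-5-(2-methylbut-3-en-2-yl)benzaldehyde | O=Cc1cc(C(C)(C)C=C)c(O)cc1O[Si](C)(C)C(C)(C)C | intermediate
17 | 2,4-bis[(tert-butyldimethylsilyl)oxy]-5-(2-methylbut-3-en-2-yl)benzaldehyde | O=Cc1cc(C(C)(C)C=C)c(O[Si](C)(C)C(C)(C)C)cc1O[Si](C)(C)C(C)(C)C | intermediate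
18 | (4-bromobut-1-yn-1-yl)trimethylsilane | C[Si](C)(C)C#CCCBr | starting material
19 | [4-(trimethylsilyl)but-3-yn-1-yl]magnesium bromide | C[Si](C)(C)C#CCC[Mg]Br | intermediate
20 | 1-{2,4-bis[(tert-butyldimethylsilyl)oxy]-5-(2-methylbut-3-en-2-yl)phenyl}-5-(trimethylsilyl)pent-4-yn-1-ol (racemic) | C[Si](C)(C)C#CCCC(O)c1cc(C(C)(C)C=C)c(O[Si](C)(C)C(C)(C)C)cc1O[Si](C)(C)C(C)(C)C | intermediate
21 | (5-{2,4-bis[(tert-butyldimethylsilyl)oxy]-5-(2-methylbut-3-en-2-yl)phenyl}pent-1-yn-1-yl)trimethylsilane | C[Si](C)(C)C#CCCCc1cc(C(C)(C)C=C)c(O[Si](C)(C)C(C)(C)C)cc1O[Si](C)(C)C(C)(C)C | intermediate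
22 | 1,5-bis[(tert-butyldimethylsilyl)oxy]-2-(2-methylbut-3-en-2-yl)-4-(pent-4-yn-1-yl)benzene (ring A pent-4-ynyl arene) | C#CCCCc1cc(C(C)(C)C=C)c(O[Si](C)(C)C(C)(C)C)cc1O[Si](C)(C)C(C)(C)C | intermediate
23 | pyran-fused rhodacyclopentadiene from 11 (cationic, BINAP on rhodium; BINAP and BF4 not drawn) | CC(C)=CCC1=C2CCC(C)(C)OC2=C([Si](C)(C)Cc2ccccc2)[Rh]1 | intermediate
24 | benzyl{6-[3-(2,4-bis[(tert-butyldimethylsilyl)oxy]-5-(2-methylbut-3-en-2-yl)phenyl)propyl]-2,2-dimethyl-5-(3-methylbut-2-en-1-yl)chroman-8-yl}dimethylsilane | C=CC(C)(C)c1cc(CCCc2cc([Si](C)(C)Cc4ccccc4)c3c(c2CC=C(C)C)CCC(C)(C)O3)c(O[Si](C)(C)C(C)(C)C)cc1O[Si](C)(C)C(C)(C)C | intermediate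
25 | {6-[3-(2,4-dihydroxy-5-(2-methylbut-3-en-2-yl)phenyl)propyl]-2,2-dimethyl-5-(3-methylbut-2-en-1-yl)chroman-8-yl}dimethylsilanol | C=CC(C)(C)c1cc(CCCc2cc([Si](C)(C)O)c3c(c2CC=C(C)C)CCC(C)(C)O3)c(O)cc1O | intermediate
26 | kazinol D | C=CC(C)(C)c1cc(CCCc2cc(O)c3c(c2CC=C(C)C)CCC(C)(C)O3)c(O)cc1O | target

## Step count

- Total step count: 13.
- Longest linear sequence: 9 steps (12 to 26, steps 5 to 13).
- The diyne branch adds 4 steps before the union.

## Steps most likely to fail

**1. Step 12.**
- What may go wrong: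
  - The Lewis acidic cationic rhodium may cause heterolysis or retro-ene loss of the tertiary alkyl group from the ynol ether before the metallacycle forms.
  - Oxidative cyclisation of a diyne substituted at both termini may be so slow that self-trimerisation of the terminal alkyne takes over.
  - Regiocontrol in the insertion may erode.
- Fallback (known chemistry; sets out from 3 and 22, rejoins at 26). Ring B is built onto a ready-made pyran by a Dötz benzannulation, and the C8 oxygen comes from the carbene.
  - Alkynol 3 is cycloisomerised in the endo mode through a tungsten vinylidene (W(CO)6, Et3N, THF, hν) to 2,2-dimethyl-3,4-dihydro-2H-pyran F1.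
  - α-Lithiation (t-BuLi, THF), addition to Cr(CO)6 and O-methylation with Me3OBF4 give the zerovalent chromium Fischer carbene complex (CO)5Cr=C(OMe)(6,6-dimethyl-5,6-dihydro-4H-pyran-2-yl) F2.
  - Heating F2 and 22 in THF at 55 °C, followed by exposure to air, should give 8-methoxychroman-5-ol F3. The carbene carbon becomes C8, the enol ether C=C becomes C8a–C4a, one CO becomes C5, and the alkyne supplies C6–C7 with its larger substituent next to the new phenol carbon.
  - Tf2O and 2,6-lutidine give aryl triflate F4.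
  - Stille coupling with tributyl(3-methylbut-2-en-1-yl)stannane (Pd(PPh3)4, LiCl, DMF) installs the C5 side chain in 5-prenyl-8-methoxychroman F5.
  - TBAF gives 8-O-methylkazinol D F6.
  - NaSEt in hot DMF removes the methyl group by SN2 attack and gives 26.

**2. Step 13.**
- What may go wrong:
  - Fluoride may cleave the aryl–silicon bond (protodesilylation at C8) in competition with the benzyl–silicon bond.
  - The liberated electron-rich phenolates may be over-oxidised in basic peroxide.
- Fallback (sets out from 8, rejoins at 26). The safety-catch silane is replaced by a silicon group that already carries oxygen, so oxidation needs no fluoride and runs while ring A is still protected.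
  - Compound 8 is taken to acetylide 10 as in step 4 and trapped with chloro(isopropoxy)dimethylsilane to give isopropoxysilyl diyne F7.
  - The cycloaddition of step 12 with 22 gives 8-(isopropoxydimethylsilyl)chroman F8.
  - Fluoride-free Tamao oxidation (30 % H2O2, KHCO3, THF/MeOH) gives 8-hydroxychroman bis(silyl ether) F9.
  - TBAF at 0 °C then gives 26.

**3. Step 7.**
- What may go wrong:
  - Rearrangement may go partly to C3.
  - The first-formed phenol may react on by the abnormal Claisen pathway or by ring closure onto the alkene at the high temperature.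
  - The prenyl group may be lost thermally.
  - Silyl groups may scramble between phenols.
- Fallback (sets out from 12, rejoins at 17). The quaternary carbon is made by cross-coupling in place of a sigmatropic shift.
  - Bromination of 12 (Br2, AcOH) gives 5-bromo-2,4-dihydroxybenzaldehyde F10.
  - MOMCl and i-Pr2NEt give 5-bromo-2,4-bis(methoxymethoxy)benzaldehyde F11.
  - Branched-selective (γ) Suzuki–Miyaura coupling with 3-methylbut-2-enylboronic acid pinacol ester (Pd(OAc)2, bulky dialkylbiarylphosphine, aq K3PO4, THF, 40 °C) gives 2,4-bis(methoxymethoxy)-5-(2-methylbut-3-en-2-yl)benzaldehyde F12.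
  - Mild acid methanolysis (cat. TsOH, MeOH, rt) gives 2,4-dihydroxy-5-(2-methylbut-3-en-2-yl)benzaldehyde F13.
  - Double silylation (TBSCl, imidazole, DMAP, DMF) gives 17.

## Further compounds

F1 | step 12 | 2,2-dimethyl-3,4-dihydro-2H-pyran | CC1(C)CCC=CO1
F2 | step 12 | (CO)5Cr=C(OMe)(6,6-dimethyl-5,6-dihydro-4H-pyran-2-yl) | COC(=[Cr])C1=CCCC(C)(C)O1.[C-]#[O+].[C-]#[O+].[C-]#[O+].[C-]#[O+].[C-]#[O+]
F3 | step 12 | 6-[3-(2,4-bis[(tert-butyldimethylsilyl)oxy]-5-(2-methylbut-3-en-2-yl)phenyl)propyl]-8-methoxy-2,2-dimethylchroman-5-ol | C=CC(C)(C)c1cc(CCCc2cc(OC)c3c(c2O)CCC(C)(C)O3)c(O[Si](C)(C)C(C)(C)C)cc1O[Si](C)(C)C(C)(C)C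
F4 | step 12 | the 5-trifluoromethanesulfonate of F3 | C=CC(C)(C)c1cc(CCCc2cc(OC)c3c(c2OS(=O)(=O)C(F)(F)F)CCC(C)(C)O3)c(O[Si](C)(C)C(C)(C)C)cc1O[Si](C)(C)C(C)(C)C
F5 | step 12 | 8-O-methylkazinol D bis(tert-butyldimethylsilyl) ether | C=CC(C)(C)c1cc(CCCc2cc(OC)c3c(c2CC=C(C)C)CCC(C)(C)O3)c(O[Si](C)(C)C(C)(C)C)cc1O[Si](C)(C)C(C)(C)C
F6 | step 12 | 8-O-methylkazinol D | C=CC(C)(C)c1cc(CCCc2cc(OC)c3c(c2CC=C(C)C)CCC(C)(C)O3)c(O)cc1O
F7 | step 13 | ({[2,9-dimethyldec-8-en-5-yn-2-yl]oxy}ethynyl)(isopropoxy)dimethylsilane | CC(C)=CCC#CCCC(C)(C)OC#C[Si](C)(C)OC(C)C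
F8 | step 13 | 8-(isopropoxydimethylsilyl) analogue of 24 | C=CC(C)(C)c1cc(CCCc2cc([Si](C)(C)OC(C)C)c3c(c2CC=C(C)C)CCC(C)(C)O3)c(O[Si](C)(C)C(C)(C)C)cc1O[Si](C)(C)C(C)(C)C
F9 | step 13 | kazinol D ring A bis(tert-butyldimethylsilyl) ether | C=CC(C)(C)c1cc(CCCc2cc(O)c3c(c2CC=C(C)C)CCC(C)(C)O3)c(O[Si](C)(C)C(C)(C)C)cc1O[Si](C)(C)C(C)(C)C
F10 | step 7 | 5-bromo-2,4-dihydroxybenzaldehyde | O=Cc1cc(Br)c(O)cc1O
F11 | step 7 | 5-bromo-2,4-bis(methoxymethoxy)benzaldehyde | O=Cc1cc(Br)c(OCOC)cc1OCOC
F12 | step 7 | 2,4-bis(methoxymethoxy)-5-(2-methylbut-3-en-2-yl)benzaldehyde | O=Cc1cc(C(C)(C)C=C)c(OCOC)cc1OCOC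
F13 | step 7 | 2,4-dihydroxy-5-(2-methylbut-3-en-2-yl)benzaldehyde | O=Cc1cc(C(C)(C)C=C)c(O)cc1O
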